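**Retrosynthetic overview** (phthalide numbering; unit A = butenolide half, unit B = primed, propellane half)
1. Target 10 ⇒ open the B-ring enol lactone O2′–C3′ bond: a syn 5-exo-dig O–H addition to an alkyne is what fixes the (3′E)-butylidene ⇒ lactone acid 9.
2. 9 ⇒ open the A-ring enol lactone O2–C3 bond (anti 5-exo-dig addition, fixes 3Z) ⇒ diacid 8 ⇒ diester 7.
3. 7 ⇒ enantioselective crossed [2+2] photodimerisation of dienynoate 6 (C6–C7a′ and C7–C3a′; all four stereocentres).
4. 6 ⇒ Sonogashira coupling of dienyl triflate 4 with pent-1-yne 5; 4 ⇒ β-keto ester 3 ⇒ Birch reduction/hydrolysis of methyl 2-methoxybenzoate 1.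
5. Ring order: cyclohexadiene (from the arene) → cyclobutane → lactone A → lactone B.

Assumption: the prolinol-derived catalyst in step 4 is the enantiomer that gives the configuration drawn.

Step 1
Reactants: 1 methyl 2-methoxybenzoate
Product: 3 methyl 2-hydroxycyclohexa-1,5-diene-1-carboxylate, via methyl 2-methoxycyclohexa-2,5-diene-1-carboxylate 2 (not isolated)
Conditions: K (2.2 equiv), t-BuOH (1.0 equiv), NH3(l)/THF, −78 °C; NH4Cl; then 1 M HCl, THF, 0 °C
Reagents that add atoms: water (O)
Why: Birch reduction of a benzoate ester places the new hydrogens ipso and para to the ester, and mild acid hydrolysis of the resulting enol ether unmasks the β-keto ester, held as its hydrogen-bonded dienol; no stereocentre survives.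

Step 2
Reactants: 3 methyl 2-hydroxycyclohexa-1,5-diene-1-carboxylate
Product: 4 methyl 2-(trifluoromethanesulfonyloxy)cyclohexa-1,5-diene-1-carboxylate
Conditions: Tf2O (1.1 equiv), i-Pr2NEt (1.3 equiv), CH2Cl2, −78 → 0 °C
Reagents that add atoms: trifluoromethanesulfonic anhydride (O=S(=O)(OS(=O)(=O)C(F)(F)F)C(F)(F)F)
Why: Enol triflate formation at the only ketone oxygen of the β-keto ester fixes the diene pattern (ester carbon next to CH=, triflate carbon next to CH2).

Step 3
Reactants: 4 methyl 2-(trifluoromethanesulfonyloxy)cyclohexa-1,5-diene-1-carboxylate; 5 pent-1-yne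
Product: 6 methyl 2-(pent-1-yn-1-yl)cyclohexa-1,5-diene-1-carboxylate
Conditions: PdCl2(PPh3)2 (2 mol %), CuI (4 mol %), Et3N, THF, 23 °C
Reagents that add atoms: none
Why: Sonogashira coupling of an activated alkenyl triflate with a terminal alkyne; the ring double bonds are untouched.

Step 4
Reactants: 6 methyl 2-(pent-1-yn-1-yl)cyclohexa-1,5-diene-1-carboxylate (two molecules)
Product: 7 dimethyl 7,10-di(pent-1-yn-1-yl)tricyclo[6.4.0.0(2,7)]dodeca-3,9-diene-2,9-dicarboxylate (cis-syn-cis; H-1/H-8/2-CO2Me/7-alkynyl on the face opposite both rings)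
Conditions: AlBr3-activated diarylprolinol B-aryl-oxazaborolidine (25 mol %, enantiomer giving 7), [Ir(ppy)2(dtbbpy)]PF6 (1 mol %), 450 nm LED, CH2Cl2, −78 °C
Reagents that add atoms: none
Why: Proposed new method: Lewis-acid-gated triplet sensitisation, in which only the ester bound to the chiral Lewis acid is within reach of the low-energy sensitiser; its triplet bonds through Cα (C1) to the unsubstituted diene terminus (C5) of a free molecule, and the allyl/propargyl 1,4-diradical closes C2–C6 on the unshielded face with ring A stacked over the carbocycle of B, away from the Lewis-acid-loaded ester, which sets the cis-syn-cis cyclobutane and all four stereocentres; the closest known reaction is the chiral-Lewis-acid-catalysed, triplet-sensitised enantioselective [2+2] photocycloaddition of cinnamate esters and enones with styrenes and dienes.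

Step 5
Reactants: 7 dimethyl 7,10-di(pent-1-yn-1-yl)tricyclo[6.4.0.0(2,7)]dodeca-3,9-diene-2,9-dicarboxylate
Product: 8 7,10-di(pent-1-yn-1-yl)tricyclo[6.4.0.0(2,7)]dodeca-3,9-diene-2,9-dicarboxylic acid (same configuration)
Conditions: Me3SnOH (8 equiv), ClCH2CH2Cl, 75 °C; 1 M HCl work-up
Reagents that add atoms: trimethyltin hydroxide (C[Sn](C)(C)O)
Why: Tin-assisted near-neutral methyl ester hydrolysis cleaves both esters, including the hindered quaternary one, without touching the alkynes; no centre is epimerisable.

Step 6
Reactants: 8 7,10-di(pent-1-yn-1-yl)tricyclo[6.4.0.0(2,7)]dodeca-3,9-diene-2,9-dicarboxylic acid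
Product: 9 lactone acid (unit A closed to the (3Z)-3-butylidene butenolide; unit B still 7a′-CO2H/3a′-pent-1-ynyl)
Conditions: DBU (20 mol %), MeCN, 40 °C; AcOH quench
Reagents that add atoms: none
Why: Amine-base-catalysed anti 5-exo-dig addition of the carboxylate to the conjugated enyne (as for 2-alkynylbenzoic acids giving (Z)-3-ylidenephthalides) puts O and H trans, i.e. the (3Z)-butylidene; the unconjugated alkynoic acid of unit B does not react with base alone.

Step 7
Reactants: 9 lactone acid
Product: 10 target, the (3Z,3′E)-6,7:3a′,7a′ cyclobutane dimer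
Conditions: Ru3(CO)12 (3 mol %), toluene, 90 °C, Ar, dark
Reagents that add atoms: none
Why: Proposed new method: inner-sphere syn hydro-acyloxylation, in which O–H oxidative addition of the acid to Ru(0), 5-exo syn insertion of the tethered alkyne into Ru–O (or Ru–H) and C–H (or C–O) reductive elimination with retention put O and H cis on the new double bond, giving the contra-thermodynamic (3′E)-butylidene (propyl cis to C3a′), whereas π-acid catalysts (Au, Ag, Hg) give the Z isomer by anti attack; the closest known reactions are the ruthenium-carbonyl-catalysed intermolecular cis-addition of carboxylic acids to internal alkynes and the insertive, E-selective lanthanide-catalysed hydroalkoxylation of alkynols.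

**Compound list**
1 | methyl 2-methoxybenzoate | COC(=O)c1ccccc1OC | starting material
2 | methyl 2-methoxycyclohexa-2,5-diene-1-carboxylate (racemic; C1 centre lost in the same step) | COC(=O)C1C=CCC=C1OC | intermediate
3 | methyl 2-hydroxycyclohexa-1,5-diene-1-carboxylate (enol form of methyl 6-oxocyclohex-2-ene-1-carboxylate) | COC(=O)C1=C(O)CCC=C1 | intermediate
4 | methyl 2-(trifluoromethanesulfonyloxy)cyclohexa-1,5-diene-1-carboxylate | COC(=O)C1=C(OS(=O)(=O)C(F)(F)F)CCC=C1 | intermediate
5 | pent-1-yne | CCCC#C | starting material
6 | methyl 2-(pent-1-yn-1-yl)cyclohexa-1,5-diene-1-carboxylate | CCCC#CC1=C(C(=O)OC)C=CCC1 | intermediate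
7 | dimethyl 7,10-di(pent-1-yn-1-yl)tricyclo[6.4.0.0(2,7)]dodeca-3,9-diene-2,9-dicarboxylate; cis-syn-cis, H-1, H-8, 2-CO2Me and 7-alkynyl on the face opposite both six-membered rings; absolute configuration as in 10 | COC(=O)C1=C(C#CCCC)CC[C@H]2[C@@H]1[C@@]3(C#CCCC)CCC=C[C@@]23C(=O)OC | intermediate
8 | the corresponding 2,9-dicarboxylic acid, same configuration | OC(=O)C1=C(C#CCCC)CC[C@H]2[C@@H]1[C@@]3(C#CCCC)CCC=C[C@@]23C(=O)O | intermediate
9 | lactone acid: unit A is the (3Z)-3-butylidene butenolide, unit B carries 7a′-CO2H and 3a′-pent-1-ynyl cis to each other, same cyclobutane configuration | CCC/C=C1\OC(=O)C2=C1CC[C@H]1[C@@H]2[C@@]2(C#CCCC)CCC=C[C@@]12C(=O)O | intermediate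
10 | (3Z,3′E,6S,7R,3a′S,7a′R)-6,7:3a′,7a′ cyclobutane dimer of ligustilide: C6–C7a′ and C7–C3a′ bonds, both carbocycles on one cyclobutane face, H-6, H-7 and the B lactone on the other, A butylidene Z, B butylidene E | CCC/C=C1\OC(=O)C2=C1CC[C@H]1[C@@H]2[C@@]23CCC=C[C@@]12C(=O)O/C3=C/CCC | target

**Step count and risks**
Total steps: 7. Longest linear sequence: 7 (the dimerisation uses two molecules of 6).

Steps most likely to fail:

- **Step 4 (proposed new method).** The dimerisation may give the other regiochemistry (terminus-to-terminus or C5–C2 bonding), [4+2] adducts or low ee. The fallback sets out from 6: ordinary triplet-sensitised [2+2] photodimerisation without a chiral catalyst (thioxanthone 10 mol %, 405 nm, CH2Cl2, 0 °C) gives the racemic head-to-tail dimer, that is 7 together with its mirror image, dimethyl ent-7,10-di(pent-1-yn-1-yl)tricyclo[6.4.0.0(2,7)]dodeca-3,9-diene-2,9-dicarboxylate F1. Regio- and diastereomers are removed by chromatography and the enantiomers are separated by preparative HPLC on a chiral stationary phase. The fallback returns to the route at 7.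

- **Step 7 (proposed new method).** The ruthenium catalyst may react by outer-sphere anti attack (giving the 3′Z isomer), isomerise the alkyne, or equilibrate E to Z on heating. The fallback sets out from 9: anti 5-exo-dig iodolactonisation (NIS, NaHCO3, MeCN, 0 °C) gives the (3′E)-3′-(1-iodobutylidene) lactone F2, with iodine trans to the ring oxygen. Radical hydrodeiodination at low temperature (Bu3SnH, Et3B/air, toluene, −78 °C) then gives 10: the bent, rapidly inverting vinyl radical is expected to take hydrogen on the side of the ring oxygen, away from the quaternary C3a′, which leaves propyl cis to C3a′. Both reactions are known types, but the E outcome of the second is a steric prediction. The fallback returns at 10.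

- **Step 5.** The quaternary ester may resist cleavage, and the conjugated enynoate may be damaged by forcing conditions. The fallback sets out from 7 and differentiates the two esters. LiOH (1.2 equiv, THF/H2O, 0 °C) hydrolyses only the unhindered conjugated ester to the mono-acid (unit A CO2H, unit B CO2Me) F3. AgNO3 (10 mol %, acetone, 23 °C) closes it by anti 5-exo-dig cyclisation to the (3Z)-butylidene butenolide methyl ester F4. LiI in refluxing EtOAc then demethylates the hindered ester by SN2 attack at the methyl group, giving 9. The fallback returns at 9 and also bypasses step 6, so it does not depend on the base-only chemoselectivity of that step.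

**Further compounds**
F1 | step 4 | dimethyl ent-7,10-di(pent-1-yn-1-yl)tricyclo[6.4.0.0(2,7)]dodeca-3,9-diene-2,9-dicarboxylate (mirror image of 7) | COC(=O)C1=C(C#CCCC)CC[C@@H]2[C@H]1[C@]3(C#CCCC)CCC=C[C@]23C(=O)OC
F2 | step 7 | (3Z)-butylidene butenolide / (3′E)-3′-(1-iodobutylidene) lactone, iodine trans to O2′ | CCC/C=C1\OC(=O)C2=C1CC[C@H]1[C@@H]2[C@@]23CCC=C[C@@]12C(=O)O/C3=C(/I)CCC
F3 | step 5 | mono-acid: unit A carboxylic acid, unit B methyl ester, both alkynes intact | OC(=O)C1=C(C#CCCC)CC[C@H]2[C@@H]1[C@@]3(C#CCCC)CCC=C[C@@]23C(=O)OC
F4 | step 5 | unit A (3Z)-3-butylidene butenolide, unit B methyl ester with 3a′-pent-1-ynyl | CCC/C=C1\OC(=O)C2=C1CC[C@H]1[C@@H]2[C@@]2(C#CCCC)CCC=C[C@@]12C(=O)OC
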